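**Retrosynthetic overview**
- Numbering: ring C1=C2–C3(=O)–C4(CH3)=C5–C6(O)–C7–C8(O‑tigloyl)–C9–C10(CH3)(OH); lactone C6–O–C12(=O)–C11(=C13H2)–C7. The strategy rests on the C8(O)–C9–C10(OH) unit, a β‑hydroxy carbonyl (aldol) relationship inside the ten‑membered ring whose acceptor is the methyl ketone C10(=O)–C1=C2.
- Last ring (ten‑membered carbocycle): C9–C10 is cut to the samarium enolate of a C8 bromomethyl ketone and the C10 methyl enone (SmI2 Reformatsky closure), followed by anti reduction at C8, tigloylation, C3 desilylation and C3 oxidation.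
- Open chain: C3–C4 by Nozaki–Hiyama–Kishi coupling of the Z‑alkenyl iodide with (E)‑4,4‑dimethoxybut‑2‑enal; C10 methyl by Grignard addition and oxidation; C8–C9 bromomethyl ketone from an acetonide (diol, bromohydrin, ketone).
- First ring (α‑methylene‑γ‑lactone): C6–C7 and O–C12 by anti allylboration–lactonisation of (Z)‑3‑iodobut‑2‑enal (from but‑2‑yn‑1‑ol) with a 2‑(methoxycarbonyl)allylboronate made from (R)‑glyceraldehyde acetonide.
- Ring order: lactone (step 6), then the ten‑membered ring (step 15).

Key step: step 15

Assumption 1: C3 is formed in step 7 without control and becomes a ketone in step 19; structures are written for one C3 epimer, the other is separated at 16 and carried through the same steps, and both are to be tried in step 15.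
Assumption 2: C10 of 18 is an epimer mixture that converges in step 11; 22 and 24 are β‑acyloxy ketones (C8 ketone, C6 lactone oxygen), so they are kept away from base throughout.

Step 1
Reactants: 1 but‑2‑yn‑1‑ol
Product: 3 (Z)‑3‑iodobut‑2‑en‑1‑ol, via cyclic alkenylaluminate 2 (not isolated)
Conditions: NaAlH2(OCH2CH2OMe)2, THF, 0 °C → rt; then I2, THF, −78 → 0 °C
Reagents that add atoms: iodine, [I][I]
Why: Hydroxyl‑directed trans‑hydroalumination of the propargylic alcohol places aluminium on C3 inside a five‑membered alkoxyaluminate, and iodinolysis of the C–Al bond with retention gives the Z‑iodoalkene, a standard preparation of 3‑iodoallylic alcohols.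

Step 2
Reactants: 3 (Z)‑3‑iodobut‑2‑en‑1‑ol
Product: 4 (Z)‑3‑iodobut‑2‑enal
Conditions: MnO2, CH2Cl2, rt, dark
Reagents that add atoms: none
Why: MnO2 allylic oxidation is neutral and leaves the alkenyl iodide and its geometry untouched; the light‑sensitive enal is used at once.

Step 3
Reactants: 5 (R)‑2,2‑dimethyl‑1,3‑dioxolane‑4‑carbaldehyde
Product: 6 (S)‑4‑ethynyl‑2,2‑dimethyl‑1,3‑dioxolane
Conditions: dimethyl (1‑diazo‑2‑oxopropyl)phosphonate, K2CO3, MeOH, 0 °C → rt
Reagents that add atoms: dimethyl (1‑diazo‑2‑oxopropyl)phosphonate, COP(=O)(OC)C(=[N+]=[N-])C(C)=O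
Why: Ohira–Bestmann (Seyferth–Gilbert) homologation converts the aldehyde into the terminal alkyne under conditions mild enough for this α‑alkoxy aldehyde to keep its configuration.

Step 4
Reactants: 6 (S)‑4‑ethynyl‑2,2‑dimethyl‑1,3‑dioxolane
Product: 8 methyl 3‑[(4S)‑2,2‑dimethyl‑1,3‑dioxolan‑4‑yl]prop‑2‑ynoate, via lithium acetylide 7 (not isolated)
Conditions: n‑BuLi, THF, −78 °C; then ClCO2Me, −78 → 0 °C
Reagents that add atoms: methyl chloroformate, COC(=O)Cl
Why: Acylation of a lithium acetylide with a chloroformate is the standard route to alk‑2‑ynoates and does not affect the acetonide.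

Step 5
Reactants: 8 methyl 3‑[(4S)‑2,2‑dimethyl‑1,3‑dioxolan‑4‑yl]prop‑2‑ynoate
Product: 10 methyl (Z)‑3‑[(4S)‑2,2‑dimethyl‑1,3‑dioxolan‑4‑yl]‑2‑[(4,4,5,5‑tetramethyl‑1,3,2‑dioxaborolan‑2‑yl)methyl]prop‑2‑enoate (dioxolane cis to the ester), via vinylalane 9 (not isolated)
Conditions: i‑Bu2AlH, HMPA, THF, 0 °C; then ICH2B(pin), 0 °C → rt
Reagents that add atoms: 2‑(iodomethyl)‑4,4,5,5‑tetramethyl‑1,3,2‑dioxaborolane, CC1(C)OB(CI)OC1(C)C
Why: The HMPA complex of i‑Bu2AlH adds H and Al syn across the ynoate in the conjugate sense (conjugate hydroalumination), and borylmethylation of the α‑alumino acrylate through an ate complex and 1,2‑shift with retention gives the allylboronate with the dioxolane cis to the ester, the geometry an anti allylboration needs.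

Step 6
Reactants: 4 (Z)‑3‑iodobut‑2‑enal; 10 the allylboronate
Product: 12 (4S,5S)‑4‑[(4S)‑2,2‑dimethyl‑1,3‑dioxolan‑4‑yl]‑5‑[(Z)‑2‑iodoprop‑1‑en‑1‑yl]‑3‑methylideneoxolan‑2‑one (trans‑lactone; C6 and C7 as in the target), via homoallylic borate 11 (not isolated)
Conditions: (S)‑3,3'‑bis(2,4,6‑triisopropylphenyl)‑1,1'‑binaphthyl‑2,2'‑diyl hydrogen phosphate (10 mol%), 4 Å molecular sieves, toluene, −30 °C → rt; then p‑toluenesulfonic acid (catalytic), rt
Reagents that add atoms: none
Why: This is a chiral phosphoric acid‑catalysed allylboration through a closed Zimmerman–Traxler chair in which the γ‑substituent, trans to CH2B, sits equatorial so that C6–C7 forms anti and lactonisation gives the trans‑lactone; the acid, hydrogen‑bonded to the boronate oxygen and the formyl hydrogen, is expected to direct attack to the Si face of the aldehyde, and the (S)‑dioxolane, with C8–H in the alkene plane to avoid allylic strain with the cis ester, should reinforce this by shielding the other face of C7.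

Step 7
Reactants: 12 the iodo lactone; 13 (E)‑4,4‑dimethoxybut‑2‑enal
Product: 15 C3 carbinol in which C4 of the lactone is bonded to CH(OH)–CH=CH–CH(OMe)2 (Z C4=C5 and E C1=C2), via alkenylchromium 14 (not isolated)
Conditions: CrCl2 (excess), NiCl2 (catalytic), DMSO, rt
Reagents that add atoms: none
Why: In the Nozaki–Hiyama–Kishi coupling zerovalent nickel formed in situ inserts into the C–I bond, transmetalation gives the alkenyl species of trivalent chromium with retention of the Z geometry, and this adds 1,2 to the aldehyde only, tolerating lactone, acetonide and acetal.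

Step 8
Reactants: 15 the C3 carbinol
Product: 16 C3 tert‑butyldimethylsilyl ether of 15
Conditions: TBSCl, imidazole, DMF, rt
Reagents that add atoms: tert‑butyldimethylsilyl chloride, CC(C)(C)[Si](C)(C)Cl
Why: Standard silylation of a secondary allylic alcohol under non‑acidic conditions that leave both acetals intact; the C3 epimers are separated here.

Step 9
Reactants: 16 the silyl ether acetal
Product: 17 enal with the C10 aldehyde free (E C1=C2; acetonide and silyl ether kept)
Conditions: pyridinium p‑toluenesulfonate (catalytic), acetone/H2O, rt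
Reagents that add atoms: water, O
Why: The dimethyl acetal of an enal is hydrolysed far faster than the dioxolane, which is held in place by the acetone medium, and the secondary silyl ether survives this weak acid (selective acetal hydrolysis).

Step 10
Reactants: 17 the enal
Product: 18 C10 secondary allylic carbinol (C10 epimer mixture)
Conditions: MeMgBr, THF, −78 °C
Reagents that add atoms: methylmagnesium bromide, C[Mg]Br
Why: Grignard 1,2‑addition to the unhindered enal at −78 °C is much faster than attack on the lactone carbonyl or conjugate addition to the methylene lactone.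

Step 11
Reactants: 18 the C10 carbinol
Product: 19 methyl enone (C10 ketone; E C1=C2; C3 silyl ether; C8–C9 acetonide)
Conditions: MnO2, CH2Cl2, rt
Reagents that add atoms: none
Why: MnO2 allylic oxidation converts the secondary allylic alcohol into the E‑enone under neutral conditions and removes the C10 stereocentre.

Step 12
Reactants: 19 the methyl enone acetonide
Product: 20 8,9‑diol of 19
Conditions: AcOH/H2O (4:1), rt
Reagents that add atoms: none
Why: Aqueous acetic acid hydrolyses the terminal isopropylidene acetal while the secondary silyl ether, whose ionisation is disfavoured by the adjacent enone, should survive, and the acidic medium avoids translactonisation to the freed C8 hydroxyl.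

Step 13
Reactants: 20 the 8,9‑diol
Product: 21 bromohydrin (C9 bromide and C8 hydroxyl)
Conditions: CBr4, PPh3, CH2Cl2, 0 °C
Reagents that add atoms: carbon tetrabromide, BrC(Br)(Br)Br
Why: The Appel reaction at low temperature is selective for the primary hydroxyl of a terminal 1,2‑diol, bromide displacing the primary alkoxyphosphonium ion by SN2.

Step 14
Reactants: 21 the bromohydrin
Product: 22 bromomethyl ketone: trans‑lactone carrying C7–C(=O)CH2Br with Z C4=C5 and C3 silyl ether and E methyl enone
Conditions: Dess–Martin periodinane, NaHCO3, CH2Cl2, 0 °C → rt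
Reagents that add atoms: none
Why: Dess–Martin oxidation turns the secondary bromohydrin into the α‑bromo ketone under non‑basic conditions, which is needed because the product is a β‑acyloxy ketone with an epimerisable, allylic C7–H; 22 is used without storage.

Step 15
Reactants: 22 the bromomethyl ketone
Product: 24 ten‑membered β‑hydroxy ketone (C8 ketone; C10 tertiary carbinol as in the target; C3 silyl ether; lactone intact), via samarium enolate 23 (not isolated)
Conditions: SmI2 (2.5 equiv), THF, −78 °C, 22 added slowly (final 0.002 M); then saturated aqueous NH4Cl at −78 °C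
Reagents that add atoms: none
Why: Two single‑electron transfers from divalent samarium cleave the C9–Br bond and give the oxygen‑bound enolate of trivalent samarium only at C8=C9; the oxophilic metal then binds the C10 ketone oxygen and C9 adds to C10 inside a six‑membered chelate, an intramolecular Reformatsky (samarium aldol) reaction of the type known to close medium and large rings from α‑halo carbonyl compounds. The ten‑membered carbocycle closes in the 10‑exo‑trig mode, the chain between C9 and C10 being shortened and pre‑bent by the trans‑lactone, the Z C4=C5 bond and the E C1=C2 bond. The new C10 stereocentre is set by the ketone face that the chelate presents to C9, which depends on the ring conformation imposed by C6, C7 and the C3 silyl ether; the carbinol drawn is the one needed, but the facial preference cannot be predicted with confidence, so both C3 epimers are to be cyclised. The step needs 1,2‑ and not 1,4‑addition, secured by the hard chelated enolate and by the eight‑membered ring that attack at C2 would require. It also needs C–Br reduction ahead of reduction of the enone, the γ‑silyloxy group or the methylene lactone, secured by the much faster electron transfer to the α‑bromo ketone at −78 °C without additives and by holding C3 as a silyl ether so that no ene‑dione is present. The cold quench prevents retro‑aldol opening and base‑induced loss of the lactone oxygen from C6.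

Step 16
Reactants: 24 the β‑hydroxy ketone
Product: 25 8,10‑anti diol (C8 as in the target)
Conditions: Me4NBH(OAc)3, MeCN/AcOH (1:1), −40 → −20 °C
Reagents that add atoms: none
Why: In the Evans–Saksena reduction the C10 hydroxyl exchanges an acetate on boron and delivers hydride intramolecularly to the C8 ketone through a chair that, with the ring bonds C10–C1 and C8–C7 equatorial, gives the 8,10‑anti diol, and the acidic medium is safe for the β‑acyloxy ketone.

Step 17
Reactants: 25 the anti diol; 26 tiglic acid
Product: 27 C8 tiglate of 25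
Conditions: 2,4,6‑trichlorobenzoyl chloride, Et3N, toluene, rt; then 25, 4‑(dimethylamino)pyridine, toluene, rt
Reagents that add atoms: none
Why: In the Yamaguchi esterification the mixed anhydride of tiglic acid acylates the secondary C8 hydroxyl while the tertiary C10 hydroxyl does not react, and the E‑configured tiglate cannot isomerise to a more stable form.

Step 18
Reactants: 27 the silyl ether tiglate
Product: 28 C3 alcohol (3‑hydroxy precursor of the target)
Conditions: HF·pyridine, pyridine, THF, 0 °C → rt
Reagents that add atoms: none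
Why: Buffered HF·pyridine cleaves the secondary silyl ether without the acyl migration, lactone opening or conjugate addition that a basic fluoride source could cause (desilylation).

Step 19
Reactants: 28 the C3 alcohol
Product: 29 eupaheliangolide A
Conditions: MnO2, CH2Cl2, rt
Reagents that add atoms: none
Why: MnO2 allylic oxidation converts the doubly allylic secondary C3 alcohol of either epimer into the cross‑conjugated dienone and cannot oxidise the tertiary C10 carbinol.

**Compound list**
1 | but‑2‑yn‑1‑ol | CC#CCO | starting material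
2 | sodium alkoxy(alkenyl)aluminate from 1 (five‑membered O–CH2–CH=C(CH3)–Al ring, two 2‑methoxyethoxy groups on Al; not isolated) | CC1=CCO[Al-]1(OCCOC)OCCOC.[Na+] | intermediate
3 | (Z)‑3‑iodobut‑2‑en‑1‑ol | C/C(I)=C/CO | intermediate
4 | (Z)‑3‑iodobut‑2‑enal | C/C(I)=C/C=O | intermediate
5 | (R)‑2,2‑dimethyl‑1,3‑dioxolane‑4‑carbaldehyde | CC1(C)OC[C@H](C=O)O1 | starting material
6 | (S)‑4‑ethynyl‑2,2‑dimethyl‑1,3‑dioxolane | CC1(C)OC[C@H](C#C)O1 | intermediate
7 | lithium acetylide of 6 (not isolated) | [Li]C#C[C@H]1COC(C)(C)O1 | intermediate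
8 | methyl 3‑[(4S)‑2,2‑dimethyl‑1,3‑dioxolan‑4‑yl]prop‑2‑ynoate | COC(=O)C#C[C@H]1COC(C)(C)O1 | intermediate
9 | methyl 2‑(diisobutylalumanyl)‑3‑[(4S)‑2,2‑dimethyl‑1,3‑dioxolan‑4‑yl]prop‑2‑enoate, dioxolane cis to the ester (not isolated) | COC(=O)/C(=C\[C@H]1COC(C)(C)O1)[Al](CC(C)C)CC(C)C | intermediate
10 | methyl (Z)‑3‑[(4S)‑2,2‑dimethyl‑1,3‑dioxolan‑4‑yl]‑2‑[(4,4,5,5‑tetramethyl‑1,3,2‑dioxaborolan‑2‑yl)methyl]prop‑2‑enoate | COC(=O)/C(CB1OC(C)(C)C(C)(C)O1)=C\[C@H]2COC(C)(C)O2 | intermediate
11 | open‑chain anti adduct: methyl 2‑methylidene ester, C7 bearing the (S)‑dioxolane, C6 bearing O–B(pin) and the (Z)‑2‑iodoprop‑1‑enyl group (not isolated) | C=C(C(=O)OC)[C@H]([C@H]1COC(C)(C)O1)[C@H](OB2OC(C)(C)C(C)(C)O2)/C=C(/C)I | intermediate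
12 | (4S,5S)‑4‑[(4S)‑2,2‑dimethyl‑1,3‑dioxolan‑4‑yl]‑5‑[(Z)‑2‑iodoprop‑1‑en‑1‑yl]‑3‑methylideneoxolan‑2‑one | C=C1C(=O)O[C@H](/C=C(/C)I)[C@H]1[C@H]2COC(C)(C)O2 | intermediate
13 | (E)‑4,4‑dimethoxybut‑2‑enal | COC(OC)/C=C/C=O | starting material
14 | alkenylchromium dichloride from 12 (CrCl2 in place of iodine at C4, Z retained; not isolated) | C=C1C(=O)O[C@H](/C=C(/C)[Cr](Cl)Cl)[C@H]1[C@H]2COC(C)(C)O2 | intermediate
15 | C3 carbinol: lactone of 12 with C4 bonded to CH(OH)–CH=CH–CH(OMe)2 (E), Z C4=C5, C3 epimer as drawn | C=C1C(=O)O[C@H](/C=C(/C)[C@@H](O)/C=C/C(OC)OC)[C@H]1[C@H]2COC(C)(C)O2 | intermediate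
16 | C3 tert‑butyldimethylsilyl ether of 15 | C=C1C(=O)O[C@H](/C=C(/C)[C@@H](O[Si](C)(C)C(C)(C)C)/C=C/C(OC)OC)[C@H]1[C@H]2COC(C)(C)O2 | intermediate
17 | enal: 16 with the acetal converted into the C10 aldehyde | C=C1C(=O)O[C@H](/C=C(/C)[C@@H](O[Si](C)(C)C(C)(C)C)/C=C/C=O)[C@H]1[C@H]2COC(C)(C)O2 | intermediate
18 | C10 secondary carbinol (C10 epimer mixture) | C=C1C(=O)O[C@H](/C=C(/C)[C@@H](O[Si](C)(C)C(C)(C)C)/C=C/C(C)O)[C@H]1[C@H]2COC(C)(C)O2 | intermediate
19 | methyl enone: C10 ketone, E C1=C2, C3 silyl ether, C8–C9 acetonide | C=C1C(=O)O[C@H](/C=C(/C)[C@@H](O[Si](C)(C)C(C)(C)C)/C=C/C(C)=O)[C@H]1[C@H]2COC(C)(C)O2 | intermediate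
20 | 8,9‑diol of 19 | C=C1C(=O)O[C@H](/C=C(/C)[C@@H](O[Si](C)(C)C(C)(C)C)/C=C/C(C)=O)[C@H]1[C@H](O)CO | intermediate
21 | bromohydrin: C9 bromide, C8 hydroxyl | C=C1C(=O)O[C@H](/C=C(/C)[C@@H](O[Si](C)(C)C(C)(C)C)/C=C/C(C)=O)[C@H]1[C@H](O)CBr | intermediate
22 | bromomethyl ketone, key‑step precursor: trans‑lactone with C7–C(=O)CH2Br, Z C4=C5, C3 silyl ether, E methyl enone | C=C1C(=O)O[C@H](/C=C(/C)[C@@H](O[Si](C)(C)C(C)(C)C)/C=C/C(C)=O)[C@H]1C(=O)CBr | intermediate
23 | samarium enolate of 22, C8(O–SmI2)=C9H2 (not isolated) | C=C1C(=O)O[C@H](/C=C(/C)[C@@H](O[Si](C)(C)C(C)(C)C)/C=C/C(C)=O)[C@H]1C(=C)O[Sm](I)I | intermediate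
24 | ten‑membered β‑hydroxy ketone: C8 ketone, C10 tertiary carbinol as in the target, C3 silyl ether, 6,12‑lactone | C=C1C(=O)O[C@@H]2/C=C(/C)[C@@H](O[Si](C)(C)C(C)(C)C)/C=C/[C@](C)(O)CC(=O)[C@@H]12 | intermediate
25 | 8,10‑anti diol, C8 as in the target | C=C1C(=O)O[C@@H]2/C=C(/C)[C@@H](O[Si](C)(C)C(C)(C)C)/C=C/[C@](C)(O)C[C@@H](O)[C@@H]12 | intermediate
26 | tiglic acid, (E)‑2‑methylbut‑2‑enoic acid | C/C=C(\C)C(=O)O | starting material
27 | C8 tiglate of 25 | C=C1C(=O)O[C@@H]2/C=C(/C)[C@@H](O[Si](C)(C)C(C)(C)C)/C=C/[C@](C)(O)C[C@@H](OC(=O)/C(C)=C/C)[C@@H]12 | intermediate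
28 | C3 alcohol, 3‑hydroxy precursor of the target | C=C1C(=O)O[C@@H]2/C=C(/C)[C@@H](O)/C=C/[C@](C)(O)C[C@@H](OC(=O)/C(C)=C/C)[C@@H]12 | intermediate
29 | eupaheliangolide A (6R,7R,8R,10R; 1E,4Z) | C=C1C(=O)O[C@@H]2/C=C(/C)C(=O)/C=C/[C@](C)(O)C[C@@H](OC(=O)/C(C)=C/C)[C@@H]12 | target

**Step count and risks**
Total steps: 19. Longest linear sequence: 17 steps (5 → 29, steps 3–19); the branch from 1 joins at step 6.

Most likely to fail, step 15. The samarium enolate may be protonated or add to a second molecule faster than the strained ten‑membered chelate forms, or the chelate may present the wrong ketone face and give the C10 epimer. The fallback moves the ring closure to C3–C4 and forms C9–C10 intermolecularly; it sets out from 12 and comes back at 28. Aqueous acetic acid converts 12 into the iodo diol F1, CBr4/PPh3 gives the iodo bromohydrin F2, and Dess–Martin oxidation gives the iodo bromomethyl ketone F3. (E)‑5,5‑Dimethoxypent‑3‑en‑2‑one F4 is made by Wittig reaction of 2,2‑dimethoxyacetaldehyde with 1‑(triphenylphosphoranylidene)propan‑2‑one. SmI2 added at −78 °C to F3 and an excess of F4 should give, by intermolecular Reformatsky addition, the tertiary carbinol with C10 as in the target F5 and its C10 epimer F6, to be separated by chromatography. F5 is reduced with Me4NBH(OAc)3 to the open‑chain anti diol F7, esterified at C8 with 26 under Yamaguchi conditions to the tiglate F8, and hydrolysed with pyridinium p‑toluenesulfonate in wet acetone to the enal F9. CrCl2/NiCl2 in DMSO/THF at high dilution then closes the ten‑membered ring by intramolecular Nozaki–Hiyama–Kishi reaction between C4 and C3 and gives 28, which is oxidised as in step 19.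

Second, step 6. The ester‑deactivated boronate may be activated too weakly by the phosphoric acid, so that an unselective background reaction takes over, or catalyst and resident stereocentre may oppose each other and erode facial selectivity. The fallback gives up catalyst control for substrate control plus diastereomer separation; it sets out from 4 and 10 and comes back at 12. The allylboration is run with catalytic Sc(OTf)3 in toluene, which is established for 2‑alkoxycarbonyl allylboronates and keeps the closed transition state, so only trans‑lactones form. Because the dioxolane centre is fixed, the two trans‑lactones are diastereomers: 12 and the (4R,5R)‑lactone diastereomer F10, separable by chromatography, each enantiopure.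

Third, step 16. Acetate exchange at the hindered tertiary C10 hydroxyl may be slow, so that undirected reduction competes, or the macrocycle conformation may override the chair model and hydride may reach the wrong face of C8. The fallback corrects C8 during esterification; it sets out from 24 and comes back at 27. Chelation‑controlled reduction (Et2BOMe, NaBH4, THF/MeOH, −78 °C; Narasaka–Prasad) gives the 8,10‑syn diol F11, which is also the by‑product of a poorly selective step 16. Mitsunobu esterification with 26 (PPh3, diisopropyl azodicarboxylate, toluene) inverts C8 and installs the tiglate, the tertiary hydroxyl being inert, to give 27.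

**Further compounds**
F1 | step 15 | iodo diol: 12 with the acetonide removed | C=C1C(=O)O[C@H](/C=C(/C)I)[C@H]1[C@H](O)CO
F2 | step 15 | iodo bromohydrin: C9 bromide, C8 hydroxyl | C=C1C(=O)O[C@H](/C=C(/C)I)[C@H]1[C@H](O)CBr
F3 | step 15 | iodo bromomethyl ketone | C=C1C(=O)O[C@H](/C=C(/C)I)[C@H]1C(=O)CBr
F4 | step 15 | (E)‑5,5‑dimethoxypent‑3‑en‑2‑one | COC(OC)/C=C/C(C)=O
F5 | step 15 | open‑chain β‑hydroxy ketone, C10 as in the target, alkenyl iodide and dimethyl acetal termini | C=C1C(=O)O[C@H](/C=C(/C)I)[C@H]1C(=O)C[C@@](C)(O)/C=C/C(OC)OC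
F6 | step 15 | C10 epimer of F5 | C=C1C(=O)O[C@H](/C=C(/C)I)[C@H]1C(=O)C[C@](C)(O)/C=C/C(OC)OC
F7 | step 15 | open‑chain 8,10‑anti diol | C=C1C(=O)O[C@H](/C=C(/C)I)[C@H]1[C@H](O)C[C@@](C)(O)/C=C/C(OC)OC
F8 | step 15 | C8 tiglate of F7 | C=C1C(=O)O[C@H](/C=C(/C)I)[C@H]1[C@H](OC(=O)/C(C)=C/C)C[C@@](C)(O)/C=C/C(OC)OC
F9 | step 15 | enal: F8 with the acetal hydrolysed | C=C1C(=O)O[C@H](/C=C(/C)I)[C@H]1[C@H](OC(=O)/C(C)=C/C)C[C@@](C)(O)/C=C/C=O
F10 | step 6 | (4R,5R)‑lactone diastereomer of 12 with the same (4S)‑dioxolane | C=C1C(=O)O[C@@H](/C=C(/C)I)[C@@H]1[C@H]2COC(C)(C)O2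
F11 | step 16 | 8,10‑syn diol, C8 epimer of 25 | C=C1C(=O)O[C@@H]2/C=C(/C)[C@@H](O[Si](C)(C)C(C)(C)C)/C=C/[C@](C)(O)C[C@H](O)[C@@H]12
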